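The hydroxylated end ring (ring A; carotenoid numbering C1–C6) is closed at the C4–C5 bond. An acyclic ethyl ketone whose other α-carbon is the quaternary C1 (gem-dimethyl) can enolise only at the future C5; its potassium enolate displaces a primary chloride at C4, next to the C3 stereocentre taken unchanged from (S)-epichlorohydrin, in a 6-exo-tet C-alkylation. The same blocking makes the derived enol triflate regiospecific, fixing the tetrasubstituted C5=C6 alkene and providing the handle for a final C6–C7 Suzuki coupling of the oleoylated ring with a C31 nonaenyl boronate from commercial β-apo-8'-carotenal.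

Key step: step 4

Remark: the target is read as (3R)-β-cryptoxanthin (9Z)-octadec-9-enoate with an all-E polyene. Atoms are named by carotenoid numbering (C1 = CMe2, C2 = CH2, C3 = CH–O, C4 = CH2, C5 = C(CH3)=, C6 = ring carbon bearing the chain, C7=C8 = first chain alkene). Polyenes 17, 20 and 21 are handled under argon with exclusion of light.

Step 1
Reactants: 1 isobutyronitrile; 2 (S)-epichlorohydrin
Product: 5 (4S)-5-chloro-4-hydroxy-2,2-dimethylpentanenitrile, via lithiated isobutyronitrile 3 (not isolated), via lithium alkoxide of the chlorohydrin 4 (not isolated)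
Conditions: LiN(iPr)2 (1.05 equiv), THF, −78 °C; 2, −78 to −20 °C; then AcOH, LiCl, 0 °C to rt
Reagents that add atoms: none
Why: Alkylation of a metalated nitrile by SN2 opening of the terminal epoxide at its CH2 carbon; the C–O bond at the stereocentre of 2 is not broken, so its configuration passes unchanged into 5 (future C3), and the LiCl/AcOH quench should return any epoxide formed by chloride loss to the same chlorohydrin.

Step 2
Reactants: 5 (4S)-5-chloro-4-hydroxy-2,2-dimethylpentanenitrile
Product: 6 (4S)-4-[(tert-butyldimethylsilyl)oxy]-5-chloro-2,2-dimethylpentanenitrile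
Conditions: TBSCl, imidazole, DMF, 0 °C to rt
Reagents that add atoms: tert-butyldimethylsilyl chloride, CC(C)(C)[Si](C)(C)Cl
Why: Imidazole-mediated silyl ether formation at the secondary alcohol masks the hydroxyl against the strong bases of steps 3 to 5 and prevents epoxide closure onto the CH2Cl group.

Step 3
Reactants: 6 (4S)-4-[(tert-butyldimethylsilyl)oxy]-5-chloro-2,2-dimethylpentanenitrile; 7 ethyllithium
Product: 9 (6S)-6-[(tert-butyldimethylsilyl)oxy]-7-chloro-4,4-dimethylheptan-3-one, via lithium ketimide 8 (not isolated)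
Conditions: EtLi (1.2 equiv), Et2O, −78 to −20 °C; then 1 M aq. HCl, THF, 0 °C
Reagents that add atoms: water, O
Why: Addition of an organolithium to a nitrile without α-hydrogen stops at the N-lithio ketimine, which aqueous acid hydrolyses to the ethyl ketone; the low temperature should keep the primary chloride and the silyl ether intact, and the stereocentre is not involved.

Step 4
Reactants: 9 (6S)-6-[(tert-butyldimethylsilyl)oxy]-7-chloro-4,4-dimethylheptan-3-one
Product: 11 (4R)-4-[(tert-butyldimethylsilyl)oxy]-2,2,6-trimethylcyclohexan-1-one (both C6 epimers), via potassium enolate 10 (not isolated)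
Conditions: KN(SiMe3)2 (1.1 equiv), THF, −78 °C to rt (40 °C if needed)
Reagents that add atoms: none
Why: KN(SiMe3)2 removes a proton from the only enolisable α-carbon, the CH2 of the ethyl group (future C5), because the other α-carbon is the quaternary C1, and the enolate carbon then displaces chloride from the primary C4 by intramolecular SN2, which creates the C4–C5 bond. The closest known reaction type is the intramolecular C-alkylation of ω-halo ketone enolates, as used for 2,2-disubstituted cyclohexanones. Ring A (the six-membered carbocycle C1–C6) closes in the 6-(enolendo)-exo-tet mode, a favoured mode, with the leaving chloride outside the new ring. The new stereocentre (the methyl-bearing ring carbon, future C5) is formed without useful control, as an epimer mixture expected to lean toward the equatorial methyl, which is harmless because this carbon becomes sp2 in step 5; C3 is not touched, so its configuration is retained and only its descriptor changes from S to R through the new CIP ranking. The step needs C- over O-alkylation and substitution over E2: the enolate carbon can reach C4 through a chair-like six-membered transition state with near-collinear C···C–Cl alignment, a potassium enolate in THF without dipolar additive favours attack through carbon, and no free base remains after enolate formation to cause elimination.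

Step 5
Reactants: 11 (4R)-4-[(tert-butyldimethylsilyl)oxy]-2,2,6-trimethylcyclohexan-1-one
Product: 13 (4R)-4-[(tert-butyldimethylsilyl)oxy]-2,6,6-trimethylcyclohex-1-en-1-yl trifluoromethanesulfonate, via lithium enolate 12 (not isolated)
Conditions: LiN(iPr)2, THF, −78 to 0 °C; PhNTf2, −78 °C to rt
Reagents that add atoms: N-phenylbis(trifluoromethanesulfonimide), O=S(=O)(N(c1ccccc1)S(=O)(=O)C(F)(F)F)C(F)(F)F
Why: Only the methyl-bearing α-carbon of 11 (future C5) carries a hydrogen, so both epimers should give the same tetrasubstituted lithium enolate, whose O-sulfonylation (enol triflate formation) fixes the C5=C6 double bond of the target regiospecifically.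

Step 6
Reactants: 13 (4R)-4-[(tert-butyldimethylsilyl)oxy]-2,6,6-trimethylcyclohex-1-en-1-yl trifluoromethanesulfonate
Product: 14 (4R)-4-hydroxy-2,6,6-trimethylcyclohex-1-en-1-yl trifluoromethanesulfonate
Conditions: HF·pyridine, pyridine, THF, 0 °C to rt
Reagents that add atoms: none
Why: Fluoride-driven cleavage of the Si–O bond (silyl ether deprotection) under buffered acidic conditions should leave the enol triflate untouched; the C3–O bond is not broken, so the configuration is retained.

Step 7
Reactants: 14 (4R)-4-hydroxy-2,6,6-trimethylcyclohex-1-en-1-yl trifluoromethanesulfonate; 15 oleoyl chloride [(9Z)-octadec-9-enoyl chloride]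
Product: 16 (1R)-3,5,5-trimethyl-4-{[(trifluoromethyl)sulfonyl]oxy}cyclohex-3-en-1-yl (9Z)-octadec-9-enoate
Conditions: pyridine, DMAP (cat.), CH2Cl2, 0 °C to rt
Reagents that add atoms: none
Why: DMAP-catalysed acylation of the secondary alcohol by the acid chloride (nucleophilic acyl transfer) forms the ester with retention at C3 and should not affect the Z alkene of the acyl chain or the enol triflate.

Step 8
Reactants: 17 all-trans-β-apo-8'-carotenal; 18 bis(4,4,5,5-tetramethyl-1,3,2-dioxaborolan-2-yl)methane
Product: 20 2-[(1E,3E,5E,7E,9E,11E,13E,15E,17E)-3,7,12,16-tetramethyl-18-(2,6,6-trimethylcyclohex-1-en-1-yl)octadeca-1,3,5,7,9,11,13,15,17-nonaen-1-yl]-4,4,5,5-tetramethyl-1,3,2-dioxaborolane, via lithiated diborylmethane 19 (not isolated)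
Conditions: lithium 2,2,6,6-tetramethylpiperidide, 18, THF, 0 °C; then 17, −78 °C to rt, dark
Reagents that add atoms: none
Why: Boron–Wittig olefination: the α-boryl carbanion adds to the aldehyde and syn elimination of the boron–oxygen pair should give the E-alkenyl boronate, which adds C7 with the required C7=C8 geometry.

Step 9
Reactants: 16 (1R)-3,5,5-trimethyl-4-{[(trifluoromethyl)sulfonyl]oxy}cyclohex-3-en-1-yl (9Z)-octadec-9-enoate; 20 C31 nonaenyl pinacol boronate
Product: 21 (3R)-β-cryptoxanthin oleate, (1R)-3,5,5-trimethyl-4-[(1E,3E,5E,7E,9E,11E,13E,15E,17E)-3,7,12,16-tetramethyl-18-(2,6,6-trimethylcyclohex-1-en-1-yl)octadeca-1,3,5,7,9,11,13,15,17-nonaen-1-yl]cyclohex-3-en-1-yl (9Z)-octadec-9-enoate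
Conditions: Pd(OAc)2 (5 mol %), SPhos (10 mol %), K3PO4, degassed THF/H2O, 40 °C, dark
Reagents that add atoms: none
Why: Suzuki–Miyaura coupling of an enol triflate with an E-alkenyl boronate joins C6 and C7 with retention of both alkene geometries; the bulky electron-rich biaryl phosphine is chosen for the hindered tetrasubstituted triflate, and the phosphate base at 40 °C should spare the ester and leave C3 untouched.

Compound list
1 | isobutyronitrile (2-methylpropanenitrile) | CC(C)C#N | starting material
2 | (S)-epichlorohydrin, (2S)-2-(chloromethyl)oxirane | ClC[C@@H]1CO1 | starting material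
3 | 2-lithio-2-methylpropanenitrile (not isolated) | [Li]C(C)(C)C#N | intermediate
4 | lithium (2S)-1-chloro-4-cyano-4-methylpentan-2-olate (not isolated) | N#CC(C)(C)C[C@H](O[Li])CCl | intermediate
5 | (4S)-5-chloro-4-hydroxy-2,2-dimethylpentanenitrile | N#CC(C)(C)C[C@H](O)CCl | intermediate
6 | (4S)-4-[(tert-butyldimethylsilyl)oxy]-5-chloro-2,2-dimethylpentanenitrile | N#CC(C)(C)C[C@H](O[Si](C)(C)C(C)(C)C)CCl | intermediate
7 | ethyllithium | [Li]CC | starting material
8 | N-lithio ketimine of ketone 9 (not isolated) | CCC(=N[Li])C(C)(C)C[C@H](O[Si](C)(C)C(C)(C)C)CCl | intermediate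
9 | (6S)-6-[(tert-butyldimethylsilyl)oxy]-7-chloro-4,4-dimethylheptan-3-one | CCC(=O)C(C)(C)C[C@H](O[Si](C)(C)C(C)(C)C)CCl | intermediate
10 | potassium (Z)-enolate of ketone 9 (not isolated) | C/C=C(\O[K])C(C)(C)C[C@H](O[Si](C)(C)C(C)(C)C)CCl | intermediate
11 | (4R)-4-[(tert-butyldimethylsilyl)oxy]-2,2,6-trimethylcyclohexan-1-one (C6 epimers) | CC1C[C@@H](O[Si](C)(C)C(C)(C)C)CC(C)(C)C1=O | intermediate
12 | lithium enolate of ketone 11 (not isolated) | CC1=C(O[Li])C(C)(C)C[C@H](O[Si](C)(C)C(C)(C)C)C1 | intermediate
13 | (4R)-4-[(tert-butyldimethylsilyl)oxy]-2,6,6-trimethylcyclohex-1-en-1-yl trifluoromethanesulfonate | CC1=C(OS(=O)(=O)C(F)(F)F)C(C)(C)C[C@H](O[Si](C)(C)C(C)(C)C)C1 | intermediate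
14 | (4R)-4-hydroxy-2,6,6-trimethylcyclohex-1-en-1-yl trifluoromethanesulfonate | O[C@@H]1CC(C)=C(OS(=O)(=O)C(F)(F)F)C(C)(C)C1 | intermediate
15 | oleoyl chloride, (9Z)-octadec-9-enoyl chloride | CCCCCCCC/C=C\CCCCCCCC(=O)Cl | starting material
16 | (1R)-3,5,5-trimethyl-4-{[(trifluoromethyl)sulfonyl]oxy}cyclohex-3-en-1-yl (9Z)-octadec-9-enoate | CCCCCCCC/C=C\CCCCCCCC(=O)O[C@@H]1CC(C)=C(OS(=O)(=O)C(F)(F)F)C(C)(C)C1 | intermediate
17 | all-trans-β-apo-8'-carotenal, (2E,4E,6E,8E,10E,12E,14E,16E)-2,6,11,15-tetramethyl-17-(2,6,6-trimethylcyclohex-1-en-1-yl)heptadeca-2,4,6,8,10,12,14,16-octaenal | O=C/C(C)=C/C=C/C(C)=C/C=C/C=C(C)/C=C/C=C(C)/C=C/C1=C(C)CCCC1(C)C | starting material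
18 | bis(4,4,5,5-tetramethyl-1,3,2-dioxaborolan-2-yl)methane | CC1(C)OB(CB2OC(C)(C)C(C)(C)O2)OC1(C)C | starting material
19 | lithio-bis(4,4,5,5-tetramethyl-1,3,2-dioxaborolan-2-yl)methane (not isolated) | [Li]C(B1OC(C)(C)C(C)(C)O1)B1OC(C)(C)C(C)(C)O1 | intermediate
20 | 2-[(1E,3E,5E,7E,9E,11E,13E,15E,17E)-3,7,12,16-tetramethyl-18-(2,6,6-trimethylcyclohex-1-en-1-yl)octadeca-1,3,5,7,9,11,13,15,17-nonaen-1-yl]-4,4,5,5-tetramethyl-1,3,2-dioxaborolane | CC1(C)OB(/C=C/C(C)=C/C=C/C(C)=C/C=C/C=C(C)/C=C/C=C(C)/C=C/C2=C(C)CCCC2(C)C)OC1(C)C | intermediate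
21 | (3R)-β-cryptoxanthin oleate | CCCCCCCC/C=C\CCCCCCCC(=O)O[C@@H]1CC(C)=C(/C=C/C(C)=C/C=C/C(C)=C/C=C/C=C(C)/C=C/C=C(C)/C=C/C2=C(C)CCCC2(C)C)C(C)(C)C1 | target

Total step count: 9. Longest linear sequence: 8 steps (steps 1 to 7 and 9; step 8 is a one-step side branch).

Steps most likely to fail

Step 9. Oxidative addition and transmetalation at the enol triflate, flanked by the gem-dimethyl carbon and the methyl-bearing alkene carbon, may be so slow that triflate hydrolysis, protodeboronation of the nonaenyl boronate or ester cleavage outrun the coupling. The fallback sets out from 13 and comes back at 21; it joins the chain one bond further out, at C7=C8, by Wittig olefination. Methoxycarbonylation of 13 (Pd(OAc)2, 1,3-bis(diphenylphosphino)propane, CO, MeOH, Et3N, DMF) should give methyl (4R)-4-[(tert-butyldimethylsilyl)oxy]-2,6,6-trimethylcyclohex-1-ene-1-carboxylate F1. Reduction with iBu2AlH should give {(4R)-4-[(tert-butyldimethylsilyl)oxy]-2,6,6-trimethylcyclohex-1-en-1-yl}methanol F2. PPh3·HBr in MeOH should convert the allylic alcohol into the phosphonium salt with loss of the silyl group, giving {[(4R)-4-hydroxy-2,6,6-trimethylcyclohex-1-en-1-yl]methyl}triphenylphosphonium bromide F3. Wittig reaction of its ylide (NaOMe, MeOH/CH2Cl2) with aldehyde 17, followed by thermal Z to E equilibration, should give (3R)-β-cryptoxanthin F4, and acylation with 15 (pyridine, DMAP) leads to 21.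

Step 4. O-alkylation of the enolate (also a six-membered closure), E2 loss of HCl, or sluggish displacement at the β-silyloxy primary chloride may compete with C-alkylation. The fallback sets out from 9 and comes back at 11; it closes the same C4–C5 bond through a metalloenamine (1-azaallyl anion), which alkylates at carbon only. Condensation of 9 with cyclohexylamine (TiCl4, toluene) should give (6S)-6-[(tert-butyldimethylsilyl)oxy]-7-chloro-N-cyclohexyl-4,4-dimethylheptan-3-imine F5. Deprotonation with LiN(iPr)2 in THF and warming should give the cyclised (4R)-4-[(tert-butyldimethylsilyl)oxy]-N-cyclohexyl-2,2,6-trimethylcyclohexan-1-imine F6, and mild hydrolysis (aqueous oxalic acid) gives 11.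

Step 1. Part of the carbanion may displace chloride directly instead of opening the epoxide, which after re-opening delivers the enantiomeric chlorohydrin and lowers the enantiomeric purity; addition of the alkoxide to the nitrile is a second leak. The fallback sets out from 1 and comes back at 5; it takes the stereocentre from a kinetic resolution instead of the chiral pool. Allylation of lithiated 1 with allyl bromide should give 2,2-dimethylpent-4-enenitrile F7, and epoxidation with mCPBA the racemic 2,2-dimethyl-3-(oxiran-2-yl)propanenitrile F8. Hydrolytic kinetic resolution with 0.55 equiv H2O and chiral (salen)Co(OAc) (salen = N,N'-bis(3,5-di-tert-butylsalicylidene)-1,2-cyclohexanediamine; the catalyst enantiomer that hydrolyses the R epoxide) should leave 2,2-dimethyl-3-[(2S)-oxiran-2-yl]propanenitrile F9. LiCl/AcOH in THF opens it at the CH2 terminus to give 5.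

Further compounds
F1 | step 9 | methyl (4R)-4-[(tert-butyldimethylsilyl)oxy]-2,6,6-trimethylcyclohex-1-ene-1-carboxylate | COC(=O)C1=C(C)C[C@@H](O[Si](C)(C)C(C)(C)C)CC1(C)C
F2 | step 9 | {(4R)-4-[(tert-butyldimethylsilyl)oxy]-2,6,6-trimethylcyclohex-1-en-1-yl}methanol | OCC1=C(C)C[C@@H](O[Si](C)(C)C(C)(C)C)CC1(C)C
F3 | step 9 | {[(4R)-4-hydroxy-2,6,6-trimethylcyclohex-1-en-1-yl]methyl}triphenylphosphonium bromide | [Br-].O[C@@H]1CC(C)=C(C[P+](c2ccccc2)(c2ccccc2)c2ccccc2)C(C)(C)C1
F4 | step 9 | (3R)-β-cryptoxanthin | O[C@@H]1CC(C)=C(/C=C/C(C)=C/C=C/C(C)=C/C=C/C=C(C)/C=C/C=C(C)/C=C/C2=C(C)CCCC2(C)C)C(C)(C)C1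
F5 | step 4 | (6S)-6-[(tert-butyldimethylsilyl)oxy]-7-chloro-N-cyclohexyl-4,4-dimethylheptan-3-imine | CCC(=NC1CCCCC1)C(C)(C)C[C@H](O[Si](C)(C)C(C)(C)C)CCl
F6 | step 4 | (4R)-4-[(tert-butyldimethylsilyl)oxy]-N-cyclohexyl-2,2,6-trimethylcyclohexan-1-imine | CC1C[C@@H](O[Si](C)(C)C(C)(C)C)CC(C)(C)C1=NC2CCCCC2
F7 | step 1 | 2,2-dimethylpent-4-enenitrile | C=CCC(C)(C)C#N
F8 | step 1 | racemic 2,2-dimethyl-3-(oxiran-2-yl)propanenitrile | N#CC(C)(C)CC1CO1
F9 | step 1 | 2,2-dimethyl-3-[(2S)-oxiran-2-yl]propanenitrile | N#CC(C)(C)C[C@H]1CO1
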